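**Retrosynthetic overview**
1. Vogelin F (13) ⇐ removal of two pivalates from the 5,7-di-O-pivaloyl isoflavone 12.
2. 12 ⇐ one-step radical C–H/C–H coupling–annulation: the C3–C1′ bond forms between the α-carbon of enaminone 7 and C4 (para to OH) of the unfunctionalised phenol 11; the pyranone ring closes in the same pot with loss of Me2NH.
3. 7 ⇐ resorcinol: C-acetylation, pivaloylation, ketone-directed ortho C–H hydroxylation (third A-ring oxygen), DMF-DMA condensation.
4. 11 ⇐ resorcinol: mono-O-methylation, then ortho C-prenylation.
5. Ring order: rings A and B both come from resorcinol; ring C (the pyranone) is formed last, in the key step.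

Assumption: the target has no stereocentre and no stereogenic alkene, so it is achiral; "single enantiomer" is taken to mean the single constitution drawn.

**Route**

Step 1
Reactants: 1 resorcinol; 2 acetic acid
Product: 3, 1-(2,4-dihydroxyphenyl)ethan-1-one
Conditions: AcOH, BF3·OEt2, 90 °C; aq. NaOAc quench
Reagents that add atoms: acetic acid (2), CC(=O)O
Why: Friedel–Crafts (Nencki-type) C-acylation at C4 of resorcinol, ortho/para to both hydroxyls, and the BF2 chelate of the o-hydroxy ketone stops the reaction at mono-acylation.

Step 2
Reactants: 3
Product: 4, 4-acetyl-1,3-phenylene bis(2,2-dimethylpropanoate)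
Conditions: PivCl, Et3N, DMAP (cat.), CH2Cl2, 0 °C → rt
Reagents that add atoms: pivaloyl chloride, CC(C)(C)C(=O)Cl
Why: exhaustive O-acylation gives esters that survive TFA/TFAA, DMF-DMA and anodic oxidation, and that make ring A electron-poor so it is not oxidised in steps 3 and 7.

Step 3
Reactants: 4
Product: 5, 1-[2-hydroxy-4,6-bis(pivaloyloxy)phenyl]ethan-1-one
Conditions: Pd(OAc)2 (10 mol %), K2S2O8, TFA/TFAA (9:1), 50 °C; aq. NaHCO3 work-up
Reagents that add atoms: trifluoroacetic acid, OC(=O)C(F)(F)F (supplies the new phenolic O; the CF3CO group is lost on work-up)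
Why: ketone-directed ortho C–H oxygenation (cyclopalladation, oxidation to Pd(IV), C–O reductive elimination to the aryl trifluoroacetate, hydrolysis), with regiochemistry fixed because C6 is the only ortho C–H.

Step 4
Reactants: 5; 6 N,N-dimethylformamide dimethyl acetal (DMF-DMA)
Product: 7, (E)-3-(dimethylamino)-1-[2-hydroxy-4,6-bis(pivaloyloxy)phenyl]prop-2-en-1-one
Conditions: DMF-DMA (3 equiv), toluene, 80 °C
Reagents that add atoms: DMF-DMA (6), COC(OC)N(C)C
Why: formamide-acetal condensation with the methyl ketone gives the (E)-enaminone, while the chelated 2-OH is not methylated and the hindered pivalates resist aminolysis.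

Step 5
Reactants: 1 resorcinol; 8 dimethyl sulfate
Product: 9, 3-methoxyphenol
Conditions: Me2SO4 (1.0 equiv), NaOH, H2O/toluene, Bu4NBr (cat.), 40 °C
Reagents that add atoms: dimethyl sulfate (8), COS(=O)(=O)OC
Why: Williamson mono-methylation under statistical control, with unreacted resorcinol and the dimethyl ether removed by extraction and distillation.

Step 6
Reactants: 9; 10 prenyl bromide (1-bromo-3-methylbut-2-ene)
Product: 11, 5-methoxy-2-(3-methylbut-2-en-1-yl)phenol
Conditions: NaH, toluene, 0 °C; prenyl bromide, rt
Reagents that add atoms: prenyl bromide (10), CC(C)=CCBr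
Why: ortho C-alkylation of the tight sodium phenoxide ion pair in a non-polar solvent, favouring the less hindered ortho carbon (C6, para to OMe) over C2 between OH and OMe; the minor C2 isomer and O-prenyl ether are removed by chromatography.

Step 7 (key step)
Reactants: 7 (1 equiv); 11 (2 equiv)
Product: 12, 3-[4-hydroxy-2-methoxy-5-(3-methylbut-2-en-1-yl)phenyl]-4-oxo-4H-chromene-5,7-diyl bis(2,2-dimethylpropanoate)
Conditions: graphite(+)/Pt(–), undivided cell, 5 mA cm⁻², 2.5 F mol⁻¹, n-Bu4NBF4, 2,6-lutidine (1 equiv), HFIP/CH2Cl2 (4:1), rt; then 40 °C, 1 h
Reagents that add atoms: none (H2 and Me2NH are lost)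
Why: Proposed new method: anodic one-electron (PCET) oxidation of phenol 11 gives an HFIP-stabilised phenoxyl radical whose spin density is highest at C4 (para to O, ortho to OMe, sterically open), and this carbon adds to the nucleophilic α-carbon of push–pull alkene 7 to give an α-amino radical that is oxidised at once to the iminium, after which the dienone re-aromatises, the chelated 2-OH closes onto the iminium and Me2NH is eliminated to give the chromone; if 7 is oxidised first, its radical cation reacts at the same α-carbon with 11 as π-nucleophile (SOMO-type enamine radical-cation arylation), so both manifolds form the same C3–C1′ bond; the product phenol carries a para electron-withdrawing chromonyl group and is harder to oxidise than 11, and the prenyl alkene is oxidised only at much higher potential; closest known reaction types are the radical α-C–H functionalisation/chromone annulation of o-hydroxyaryl enaminones (thiyl, sulfonyl, CF3 and aryl radicals) and anodic dehydrogenative phenol–arene cross-coupling in HFIP.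

Step 8
Reactants: 12
Product: 13, Vogelin F, 5,7-dihydroxy-3-[4-hydroxy-2-methoxy-5-(3-methylbut-2-en-1-yl)phenyl]-4H-chromen-4-one
Conditions: K2CO3, MeOH/THF, rt → 40 °C; aq. NH4Cl
Reagents that add atoms: none
Why: base-mediated transesterification of the two aryl pivalates (activated as esters of acidic chromone phenols) leaves the 2′-OMe, the prenyl alkene and the isoflavone core intact, and avoiding acid prevents chroman formation between the 4′-OH and the prenyl group.

**Compound list**
1 | resorcinol | Oc1cccc(O)c1 | starting material
2 | acetic acid | CC(=O)O | starting material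
3 | 1-(2,4-dihydroxyphenyl)ethan-1-one | CC(=O)c1ccc(O)cc1O | intermediate
4 | 4-acetyl-1,3-phenylene bis(2,2-dimethylpropanoate) | CC(=O)c1ccc(OC(=O)C(C)(C)C)cc1OC(=O)C(C)(C)C | intermediate
5 | 1-[2-hydroxy-4,6-bis(pivaloyloxy)phenyl]ethan-1-one | CC(=O)c1c(O)cc(OC(=O)C(C)(C)C)cc1OC(=O)C(C)(C)C | intermediate
6 | N,N-dimethylformamide dimethyl acetal | COC(OC)N(C)C | starting material
7 | (E)-3-(dimethylamino)-1-[2-hydroxy-4,6-bis(pivaloyloxy)phenyl]prop-2-en-1-one | CN(C)/C=C/C(=O)c1c(O)cc(OC(=O)C(C)(C)C)cc1OC(=O)C(C)(C)C | intermediate
8 | dimethyl sulfate | COS(=O)(=O)OC | starting material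
9 | 3-methoxyphenol | COc1cccc(O)c1 | intermediate
10 | prenyl bromide | CC(C)=CCBr | starting material
11 | 5-methoxy-2-(3-methylbut-2-en-1-yl)phenol | COc1ccc(CC=C(C)C)c(O)c1 | intermediate
12 | 3-[4-hydroxy-2-methoxy-5-(3-methylbut-2-en-1-yl)phenyl]-4-oxo-4H-chromene-5,7-diyl bis(2,2-dimethylpropanoate) | COc1cc(O)c(CC=C(C)C)cc1-c1coc2cc(OC(=O)C(C)(C)C)cc(OC(=O)C(C)(C)C)c2c1=O | intermediate
13 | Vogelin F | COc1cc(O)c(CC=C(C)C)cc1-c1coc2cc(O)cc(O)c2c1=O | target

**Totals**
Total steps: 8. Longest linear sequence: 6 (1 → 3 → 4 → 5 → 7 → 12 → 13).

**Three steps most likely to fail, with fallbacks**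
1. Step 7 (radical C–H/C–H coupling–annulation). Risks are ortho (C6) or O-coupling of the phenoxyl radical, homo-coupling of 11, and oxidation of the o-prenylphenol to a chromene. Fallback: pre-functionalise ring B instead of using its C–H bond. Iodinate 9 para to the OH before prenylation, C-prenylate, and generate the aryl radical from the aryl iodide by photoredox halogen-atom transfer; it adds to the α-carbon of 7 and the same annulation follows (known aryl-radical/enaminone isoflavone synthesis).
2. Step 3 (Pd-catalysed ortho C–H hydroxylation). Risks are sluggish cyclopalladation of the ortho-substituted ketone and partial ester loss. Fallback: install the third oxygen by sterically controlled Ir-catalysed C–H borylation/oxidation. The sequence is resorcinol bis-MOM ether, C2-lithiation/acetylation, borylation at the position meta to both OMOM groups, oxidation and protection; the o-OMOM enaminone is then carried through the coupling and the pyranone is closed by acid at the end.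
3. Step 6 (ortho C-prenylation). Risks are a moderate yield and C2/O-alkylated by-products. Fallback: O-allylate 9, run a thermal aromatic Claisen rearrangement (ortho-specific [3,3] shift; the 2-allyl-5-methoxyphenol isomer is separated), then convert allyl to prenyl by olefin cross-metathesis with 2-methyl-2-butene.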